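**Plan**
- Retrosynthesis: the three aryl methyl ethers are removed last. Ring B is cut at O2–C3 (6-endo closure of an ortho-alkynyl benzoate) and at C4–C4a (Sonogashira coupling with 1-heptyne, C4a as bromide).
- The remaining benzoic acid is cut at two bonds at once, C8–O (diaryl ether) and C8a–C1 (carboxyl carbon), into the ring C phenol, an aryne and CO2.
- Enabling feature: C8 (aryloxy) and C8a (bearing C1) are neighbouring atoms of ring A, and C4a is the next atom past C8a. A C8≡C8a aryne with bromine on C4a can therefore take the phenoxide at C8 and CO2 at C8a and keep the bromide for ring B.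
- Forward order: the ring C phenol (3 steps from olivetol) and the silylaryl triflate (2 steps from 2,6-dibromo-4-methoxyphenol) are joined with CO2 to give rings A and C; then ester, alkyne, closure of ring B and demethylation.
- Stereochemistry: the target has no stereocentre and no stereogenic double bond; only regiochemistry must be controlled.

Key step: step 6

Remark: isocoumarin numbering is used (C1 carbonyl, O2, C3, C4, C4a, C5–C8, C8a); ring A is the benzo ring, ring B the pyranone, ring C the pentylresorcinol-derived ring. 2,6-Dibromo-4-methoxyphenol, olivetol, 1-heptyne and CO2 are assumed to be purchasable.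

**Route**

Step 1
Reactants: 1 2,6-dibromo-4-methoxyphenol
Product: 2 (2,6-dibromo-4-methoxyphenoxy)trimethylsilane
Conditions: HMDS (1.5 equiv), THF, 70 °C; volatiles removed in vacuo
Reagents that add atoms: hexamethyldisilazane, C[Si](C)(C)N[Si](C)(C)C
Why: O-silylation of an acidic phenol by a disilazane is driven by loss of ammonia and places the silyl group where it can later migrate to carbon.

Step 2
Reactants: 2 (2,6-dibromo-4-methoxyphenoxy)trimethylsilane
Product: 4 2-bromo-4-methoxy-6-(trimethylsilyl)phenyl trifluoromethanesulfonate, via lithium 2-bromo-4-methoxy-6-(trimethylsilyl)phenoxide 3 (not isolated)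
Conditions: n-BuLi (1.0 equiv), THF, −100 → −78 °C; then Tf2O, −100 → −78 °C
Reagents that add atoms: trifluoromethanesulfonic anhydride, O=S(=O)(OS(=O)(=O)C(F)(F)F)C(F)(F)F
Why: One equivalent of n-BuLi exchanges one of the two equivalent bromines, the ortho-lithiated aryl silyl ether undergoes the 1,3 O→C silyl shift (retro-Brook rearrangement), and the lithium phenoxide is O-triflated in the same flask, the standard entry to ortho-silylaryl triflates.

Step 3
Reactants: 5 olivetol
Product: 6 1,3-dimethoxy-5-pentylbenzene
Conditions: Me2SO4, K2CO3, acetone, reflux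
Reagents that add atoms: dimethyl sulfate, COS(=O)(=O)OC
Why: Williamson O-methylation of both phenols of a resorcinol under carbonate conditions is routine.

Step 4
Reactants: 6 1,3-dimethoxy-5-pentylbenzene
Product: 8 2,4-dimethoxy-6-pentylbenzaldehyde, via (2,4-dimethoxy-6-pentylbenzylidene)dimethyliminium chloride 7 (not isolated)
Conditions: POCl3, DMF, 0 → 70 °C; then ice, aq NaOH to pH 7, rt
Reagents that add atoms: N,N-dimethylformamide, CN(C)C=O; water, O
Why: In this Vilsmeier–Haack formylation the chloroiminium ion attacks the position para to one methoxy group and ortho to the other and to the pentyl chain, not the more hindered site between the two methoxy groups, and aqueous base hydrolyses the iminium salt to the aldehyde.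

Step 5
Reactants: 8 2,4-dimethoxy-6-pentylbenzaldehyde
Product: 10 2,4-dimethoxy-6-pentylphenol, via 2,4-dimethoxy-6-pentylphenyl formate 9 (not isolated)
Conditions: mCPBA, CH2Cl2, 0 °C → rt; NaHCO3 wash; then K2CO3 (cat.), MeOH, rt
Reagents that add atoms: 3-chloroperoxybenzoic acid, O=C(OO)c1cccc(Cl)c1
Why: In this Dakin-type Baeyer–Villiger oxidation the electron-rich aryl group migrates to oxygen in the Criegee adduct, and the resulting aryl formate is cleaved by mild methanolysis.

Step 6
Reactants: 10 2,4-dimethoxy-6-pentylphenol; 4 2-bromo-4-methoxy-6-(trimethylsilyl)phenyl trifluoromethanesulfonate; 11 carbon dioxide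
Product: 14 2-bromo-6-(2,4-dimethoxy-6-pentylphenoxy)-4-methoxybenzoic acid, via potassium 2,4-dimethoxy-6-pentylphenoxide 12 (not isolated), via 3-bromo-5-methoxybenzyne 13 (not isolated)
Conditions: KH (1.0 equiv), 18-crown-6, THF, 0 °C; CO2 (1 atm, solution saturated); then KF and 4 (1.5 equiv, added over 2 h), 0 °C → rt; then cold 1 M HCl
Reagents that add atoms: none
Why: Proposed new method: fluoride removes the silyl group and triflate departs to give aryne 13, the crown-activated phenoxide 12 adds to the aryne carbon remote from bromine (C8), and the aryl anion left on C8a, stabilised inductively by the adjacent C–Br bond, is captured by dissolved CO2 as the carboxylate, so that the C8–O and C8a–C1 bonds form in one operation. The closest known reaction types are the three-component coupling of arynes, amines and CO2 to anthranilic acids and the fluoride-mediated O-arylation of hindered phenols by silylaryl triflates. No ring is closed and no stereocentre is formed. The step needs attack at C8, which the distortion of a 3-haloaryne towards the carbon meta to the halogen should secure against the weak opposing bias of the methoxy group. It also needs carboxylation to outrun loss of bromide from the ortho-bromoaryl anion and its protonation, which a proton-free, CO2-saturated medium at 0 °C and slow, fluoride-limited release of the aryne are meant to secure. O-Carboxylation of the phenoxide is reversible, so the free phenoxide, the far better nucleophile, should carry the reaction, and the acid product can be separated from neutral by-products by base extraction.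

Step 7
Reactants: 14 2-bromo-6-(2,4-dimethoxy-6-pentylphenoxy)-4-methoxybenzoic acid
Product: 15 methyl 2-bromo-6-(2,4-dimethoxy-6-pentylphenoxy)-4-methoxybenzoate
Conditions: MeI, K2CO3, DMF, rt
Reagents that add atoms: iodomethane, CI
Why: SN2 alkylation of the carboxylate on oxygen avoids addition to the doubly ortho-substituted carboxyl carbon, at which Fischer esterification would be slow.

Step 8
Reactants: 15 methyl 2-bromo-6-(2,4-dimethoxy-6-pentylphenoxy)-4-methoxybenzoate; 16 1-heptyne
Product: 17 methyl 2-(2,4-dimethoxy-6-pentylphenoxy)-6-(hept-1-yn-1-yl)-4-methoxybenzoate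
Conditions: PdCl2(PPh3)2 (5 mol%), CuI (10 mol%), Et3N, DMF, 70 °C, sealed tube
Reagents that add atoms: none
Why: In this Sonogashira coupling the ortho ester activates the C4a–Br bond for oxidative addition to zerovalent palladium, and the copper acetylide of 1-heptyne delivers the alkyne, as is well known for methyl 2-bromobenzoates.

Step 9
Reactants: 17 methyl 2-(2,4-dimethoxy-6-pentylphenoxy)-6-(hept-1-yn-1-yl)-4-methoxybenzoate
Product: 18 8-(2,4-dimethoxy-6-pentylphenoxy)-6-methoxy-3-pentyl-1H-isochromen-1-one
Conditions: Cu(OTf)2 (10 mol%), CF3CO2H, 1,2-dichloroethane, 60 °C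
Reagents that add atoms: none
Why: Acid-promoted cyclisation of an ortho-alkynyl benzoate: the ester carbonyl oxygen, made more nucleophilic by the ortho and para oxygen substituents, attacks the activated alkyne at its distal, pentyl-bearing carbon (6-endo-dig, the δ-position of the aryl-conjugated ester), and trifluoroacetate removes the methyl group from the 1-methoxyisochromenylium ion.

Step 10
Reactants: 18 8-(2,4-dimethoxy-6-pentylphenoxy)-6-methoxy-3-pentyl-1H-isochromen-1-one
Product: 19 8-(2,4-dihydroxy-6-pentylphenoxy)-6-hydroxy-3-pentyl-1H-isochromen-1-one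
Conditions: BBr3 (8 equiv), CH2Cl2, −78 °C → rt; then H2O, 0 °C
Reagents that add atoms: none
Why: BBr3 cleaves all three aryl methyl ethers by Lewis acid complexation and bromide attack at methyl, conditions under which the isocoumarin lactone and the diaryl ether are known to persist, and hydrolysis of the aryl borates releases the triol.

**Compound list**
1 | 2,6-dibromo-4-methoxyphenol | COc1cc(Br)c(O)c(Br)c1 | starting material
2 | (2,6-dibromo-4-methoxyphenoxy)trimethylsilane | COc1cc(Br)c(O[Si](C)(C)C)c(Br)c1 | intermediate
3 | lithium 2-bromo-4-methoxy-6-(trimethylsilyl)phenoxide | COc1cc(Br)c([O-])c([Si](C)(C)C)c1.[Li+] | intermediate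
4 | 2-bromo-4-methoxy-6-(trimethylsilyl)phenyl trifluoromethanesulfonate | COc1cc(Br)c(OS(=O)(=O)C(F)(F)F)c([Si](C)(C)C)c1 | intermediate
5 | olivetol (5-pentylbenzene-1,3-diol) | CCCCCc1cc(O)cc(O)c1 | starting material
6 | 1,3-dimethoxy-5-pentylbenzene | CCCCCc1cc(OC)cc(OC)c1 | intermediate
7 | (2,4-dimethoxy-6-pentylbenzylidene)dimethyliminium chloride | CCCCCc1cc(OC)cc(OC)c1C=[N+](C)C.[Cl-] | intermediate
8 | 2,4-dimethoxy-6-pentylbenzaldehyde | CCCCCc1cc(OC)cc(OC)c1C=O | intermediate
9 | 2,4-dimethoxy-6-pentylphenyl formate | CCCCCc1cc(OC)cc(OC)c1OC=O | intermediate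
10 | 2,4-dimethoxy-6-pentylphenol | CCCCCc1cc(OC)cc(OC)c1O | intermediate
11 | carbon dioxide | O=C=O | starting material
12 | potassium 2,4-dimethoxy-6-pentylphenoxide | CCCCCc1cc(OC)cc(OC)c1[O-].[K+] | intermediate
13 | 3-bromo-5-methoxybenzyne | COC1=CC#CC(Br)=C1 | intermediate
14 | 2-bromo-6-(2,4-dimethoxy-6-pentylphenoxy)-4-methoxybenzoic acid | OC(=O)c1c(Br)cc(OC)cc1Oc1c(OC)cc(OC)cc1CCCCC | intermediate
15 | methyl 2-bromo-6-(2,4-dimethoxy-6-pentylphenoxy)-4-methoxybenzoate | COC(=O)c1c(Br)cc(OC)cc1Oc1c(OC)cc(OC)cc1CCCCC | intermediate
16 | 1-heptyne | CCCCCC#C | starting material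
17 | methyl 2-(2,4-dimethoxy-6-pentylphenoxy)-6-(hept-1-yn-1-yl)-4-methoxybenzoate | COC(=O)c1c(C#CCCCCC)cc(OC)cc1Oc1c(OC)cc(OC)cc1CCCCC | intermediate
18 | 8-(2,4-dimethoxy-6-pentylphenoxy)-6-methoxy-3-pentyl-1H-isochromen-1-one | CCCCCc1cc2cc(OC)cc(Oc3c(OC)cc(OC)cc3CCCCC)c2c(=O)o1 | intermediate
19 | 8-(2,4-dihydroxy-6-pentylphenoxy)-6-hydroxy-3-pentyl-1H-isochromen-1-one | CCCCCc1cc2cc(O)cc(Oc3c(O)cc(O)cc3CCCCC)c2c(=O)o1 | target

**Summary**
Total step count: 10. Longest linear sequence: 8 steps (steps 3, 4, 5, 6, 7, 8, 9, 10, from olivetol); the aryne branch (steps 1 and 2) joins at step 6.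

**Steps most likely to fail**

1. Step 6. The ortho-bromoaryl anion may expel bromide, giving a second aryne and oligomers, or be protonated before CO2 captures it. The phenoxide may also be held back as its carbonate. The fallback is known Ullmann chemistry; it sets out from phenol 10 and returns at acid 14. 3,5-Dibromoanisole is deprotonated between its two bromines with LiN(i-Pr)2 (THF, −78 °C) and carboxylated with CO2 to give 2,6-dibromo-4-methoxybenzoic acid F1. F1, used in excess, is then condensed with 10 (CuI, K2CO3, DMF, 110 °C). The ortho-carboxylate assists copper-mediated displacement of one of the two equivalent bromides, which should give 14 directly.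

2. Step 9. 5-Exo closure to the alkylidene phthalide, simple hydration of the alkyne, or acid-induced alkenylation of the electron-rich ring C may compete with the 6-endo closure. The fallback sets out from 17 and returns at 18. Iodine in CH2Cl2 at rt triggers 6-endo-dig attack of the ester carbonyl on the iodonium ion, with the methyl group leaving as MeI. This should give 4-iodo-8-(2,4-dimethoxy-6-pentylphenoxy)-6-methoxy-3-pentyl-1H-isochromen-1-one F2. The vinylic iodide is then removed by hydrodehalogenation (Pd(OAc)2, PPh3, HCO2Na, DMF, 80 °C) to give 18.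

3. Step 8. Oxidative addition into the C4a–Br bond, which lies next to a twisted, doubly ortho-substituted ester on an electron-rich ring, may be slow. Copper-mediated homocoupling of the alkyne or reduction of the bromide could then take over. The fallback sets out from acid 14 and returns at 18, bypassing 15 and 17. Tridecane-6,8-dione F3 is made by Claisen condensation of heptan-2-one with ethyl hexanoate (NaH, THF). It is coupled with 14 under Hurtley conditions (CuI, K3PO4, DMF, 100 °C). Carboxylate-directed C-arylation of the diketone, retro-Claisen loss of hexanoate and cyclodehydration of the aryl ketone onto the carboxylate should give 18 in one operation.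

Further compounds
F1 | step 6 | 2,6-dibromo-4-methoxybenzoic acid | COc1cc(Br)c(C(=O)O)c(Br)c1
F2 | step 9 | 4-iodo-8-(2,4-dimethoxy-6-pentylphenoxy)-6-methoxy-3-pentyl-1H-isochromen-1-one | CCCCCc1oc(=O)c2c(Oc3c(OC)cc(OC)cc3CCCCC)cc(OC)cc2c1I
F3 | step 8 | tridecane-6,8-dione | CCCCCC(=O)CC(=O)CCCCC
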